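**Plan**

- Numbering used throughout: ring A = C12–C13–C14–C15(–C16H3)–C8–C7; ring B = C12–C4–C5–C6–C7; ring C = C12–C11–C10–C9–N–C1–C2–C3=C4. The "upper face" of ring A is the face that carries ring B (C4, C6).
- Retrosynthetic cuts, in order: the two acetates and the C13–O/C15–O bonds of ring A (back to a C13 ketone and C15–H); the two C–N bonds of ring C (nitrogen from a primary sulfonamide); the C3=C4 bond (aldol/dehydration with a C3 aldehyde); the C6–C7 bond of ring B; finally C12–C4 and C12–C11, leaving 5-methylcyclohexane-1,3-dione.
- Enabling feature: the quaternary C12 lies between C13 (the secondary acetoxy carbon of ring A) and the ring-fusion carbon C7, and ring B is an acetonyl unit C4–C5(=O)–C6 closed onto C7. Ring A plus C12 is therefore a 2,2-disubstituted 5-methylcyclohexane-1,3-dione whose two carbonyls (future C13 and C7) are enantiotopic.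
- Forward order: ring A is the starting dione; C12 is quaternised (reductive alkylation, propargylation, hydration); ring B closes by the desymmetrising aldol condensation; the C1–C3 chain is added by α′-aldol/dehydration; ring C closes by double N-alkylation; ring A is then adjusted (enone, reduction, directed epoxidation, hydride opening); N-formylation, C5 oxidation and acetylation finish.
- Stereochemistry: C12 from the amino-acid catalyst (choice of carbonyl); H-7 by cis-hydrogenation relayed from C12; the C3=C4 geometry from the elimination, then held by ring C; C13 by axial hydride delivery; C15 by hydroxyl-directed epoxidation and trans-diaxial hydride opening. Three temporary centres (C15–H, the aldol centres C3/C4, the C5 carbinol) are erased on the way.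

Key step: step 4

**Remarks on the chemistry**

- Assumption: the propargylation (step 2) is taken to occur anti to the ring flap, placing the new group cis to the 5-methyl group. The trans isomer would behave identically and both series merge at 23, where C15 becomes sp2.
- Compounds 12–14 are carried as mixtures at C3 and C4; both centres vanish in step 8.
- The C5 carbinol configuration drawn for 16–28 is the sterically expected one; either epimer serves, since C5 returns to a ketone in step 19.
- The descriptor of C12 is (R) in 9 and (S) in the target for the same spatial arrangement; only the substituent priorities change.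

**Route**

Step 1
Reactants: 1 5-methylcyclohexane-1,3-dione; 2 3-(benzyloxy)propanal
Product: 4 2-[3-(benzyloxy)propyl]-5-methylcyclohexane-1,3-dione, via alkylidene dione 3 (not isolated)
Conditions: Hantzsch ester (diethyl 2,6-dimethyl-1,4-dihydropyridine-3,5-dicarboxylate), L-proline (10 mol %), CH2Cl2, rt
Reagents that add atoms: none
Why: Proline-catalysed Knoevenagel condensation gives 3, which is reduced in situ by conjugate hydride transfer from the dihydropyridine (organocatalytic three-component reductive alkylation), so that clean mono-C-alkylation at C2 is expected without O-alkylation or bis-adduct formation; no stereocentre of consequence arises because 4 is largely enolised.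

Step 2
Reactants: 4 2-[3-(benzyloxy)propyl]-5-methylcyclohexane-1,3-dione; 5 3-bromoprop-1-yne
Product: 6 2-[3-(benzyloxy)propyl]-5-methyl-2-(prop-2-yn-1-yl)cyclohexane-1,3-dione (propargyl cis to methyl)
Conditions: 1 M aq. NaOH, 60 °C
Reagents that add atoms: none
Why: SN2 C-alkylation of the sodium enolate of a 2-alkyl-1,3-dione by the propargylic halide creates the future C12 as the non-stereogenic quaternary carbon of a mirror-symmetric dione, and the cis/trans relation to the methyl group is without consequence.

Step 3
Reactants: 6 2-[3-(benzyloxy)propyl]-5-methyl-2-(prop-2-yn-1-yl)cyclohexane-1,3-dione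
Product: 7 2-[3-(benzyloxy)propyl]-5-methyl-2-(2-oxopropyl)cyclohexane-1,3-dione (2-oxopropyl cis to methyl)
Conditions: Ph3PAuCl (2 mol %), AgOSO2CF3 (2 mol %), dioxane–H2O, 60 °C
Reagents that add atoms: water, O
Why: Gold-catalysed Markovnikov hydration of the terminal alkyne (π-activation by the cationic phosphine–gold species, possibly assisted by a ring carbonyl oxygen) gives the methyl ketone and thus the prochiral triketone, the benzyl ether being inert.

Step 4
Reactants: 7 2-[3-(benzyloxy)propyl]-5-methyl-2-(2-oxopropyl)cyclohexane-1,3-dione
Product: 9 (3aR,6S)-3a-[3-(benzyloxy)propyl]-6-methyl-3,3a,6,7-tetrahydro-2H-indene-2,4(5H)-dione (C5 enone with C6=C7 and C13 ketone; methyl cis to C4), via bicyclic ketol 8 (not isolated)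
Conditions: D-phenylalanine (1 equiv), (1R)-(−)-camphor-10-sulfonic acid (0.5 equiv), DMF, 50 °C
Reagents that add atoms: none
Why: The primary amino acid condenses with the methyl ketone to the terminal enamine, whose CH2= carbon adds to one of the two enantiotopic ring carbonyls while the carboxylic acid protonates that carbonyl in a closed hydrogen-bonded transition state, and the resulting cis-fused ketol 8 is dehydrated by the sulfonic acid to cyclopentenone 9. The closest known reaction is the Hajos–Parrish (Eder–Sauer–Wiechert) amino-acid-catalysed desymmetrising aldol condensation of 2,2-disubstituted cyclic 1,3-diones, here in its acetonyl variant with a primary amino acid and a sulfonic acid co-catalyst as used for hindered 2-substituents. Ring B closes in a 5-(enolendo)-exo-trig mode (both enamine carbons end up in the ring, the carbonyl oxygen outside), which Baldwin's rules disfavour for enolates but which is the normal course of 1,4-diketone-to-cyclopentenone aldolisation under equilibrating conditions. The only lasting new stereocentre is the quaternary C12, fixed by which carbonyl the catalyst selects; the D-amino acid is chosen because L-amino acids give the (S)-ketone in the parent six-membered-enone reaction, which has the same substituent priorities, and the mirror-image (R) arrangement is needed here. The step needs enantiotopic-group selectivity (from the catalyst) and site selectivity for the C6–C7 bond, the latter secured because attack through the internal enamine carbon would give a three-membered ring and because C12 bears no hydrogen and cannot epimerise; the carbinol centre of 8 is lost on dehydration and the methyl-bearing centre is a spectator.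

Step 5
Reactants: 9 bicyclic enedione
Product: 10 13-(1,3-dioxolane) ketal of 9 (C5 enone retained)
Conditions: ethylene glycol, p-TsOH·H2O (cat.), 4 Å MS, rt
Reagents that add atoms: ethylene glycol, OCCO
Why: Acid-catalysed ketalisation is chemoselective for the saturated C13 ketone because the enone carbonyl is deactivated by conjugation (the usual differentiation of such enediones), and it masks C13 against base and hydride until step 12.

Step 6
Reactants: 10 ketal enone; 2 3-(benzyloxy)propanal
Product: 12 C4 aldol adduct [4-(3-benzyloxy-1-hydroxypropyl) derivative of 10; mixture at C3 and C4], via lithium dienolate 11 (not isolated)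
Conditions: LiN(i-Pr)2, THF, −78 °C; then 2, −78 °C; aq. NH4Cl
Reagents that add atoms: none
Why: Kinetic deprotonation can only occur at the α′-methylene C4 (C6 is vinylic and γ-deprotonation at C8 is slow at −78 °C), and the cross-conjugated lithium dienolate 11 adds to the aldehyde in a directed aldol addition whose two new centres are inconsequential because both become sp2 in step 8.

Step 7
Reactants: 12 C4 aldol adduct
Product: 13 cis-fused hydrindanone triol (C1-OH, C3-OH, C9-OH; H-7 cis to C11)
Conditions: H2 (1 atm), Pd/C, EtOAc–EtOH, rt
Reagents that add atoms: none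
Why: Heterogeneous hydrogenation saturates the C6=C7 enone bond from the cyclopentenone face opposite the ketal-bearing C13, that is cis to the C11 chain, which sets H-7 of the cis-hydrindanone, and the same catalyst hydrogenolyses both benzyl ethers.

Step 8
Reactants: 13 cis-fused hydrindanone triol
Product: 15 (E)-C3=C4 enone 1,9-bis(methanesulfonate), via tris-mesylate 14 (not isolated)
Conditions: MeSO2Cl, Et3N, CH2Cl2, −20 → 0 °C; then DBU, 0 °C → rt
Reagents that add atoms: methanesulfonyl chloride, CS(=O)(=O)Cl
Why: All three hydroxyls are mesylated and the amidine base then expels the β-mesyloxy group by E1cB elimination through the C4 enolate, which should give the 2-alkylidenecyclopentanone with C2 anti to the carbonyl ((E), the usual outcome of aldol condensation/dehydration), while the two primary mesylates remain for ring closure.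

Step 9
Reactants: 15 (E)-enone bis-mesylate
Product: 16 (E)-C5 allylic alcohol 1,9-bis(methanesulfonate)
Conditions: NaBH4, CeCl3·7H2O, MeOH, −40 → 0 °C
Reagents that add atoms: none
Why: Luche 1,2-reduction removes the Michael acceptor and the acidic γ-hydrogens before the basic cyclisation; hydride should enter from the ring-B face that bears the C11 chain, and the configuration of this temporary carbinol is irrelevant.

Step 10
Reactants: 16 allylic alcohol bis-mesylate; 17 4-methylbenzenesulfonamide
Product: 19 N-tosyl azonane (ring C closed) with C5 allylic alcohol and 13-ketal, via mono-N-alkylated sulfonamide 18 (not isolated)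
Conditions: Cs2CO3, n-Bu4NI (cat.), DMF (5 mM), 60 °C
Reagents that add atoms: none
Why: Double SN2 N-alkylation of the primary sulfonamide, in which intermolecular displacement of one primary mesylate gives 18 and its more nucleophilic N-alkylsulfonamide anion closes the nine-membered ring at high dilution (the classical sulfonamide-displacement azonane closure), helped by both chains being held on the adjacent carbons C12 and C4 with the (E)-alkene pointing C2 toward C12.

Step 11
Reactants: 19 N-tosyl azonane allylic alcohol
Product: 20 C5 acetate of 19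
Conditions: Ac2O, pyridine, DMAP (cat.), CH2Cl2, rt
Reagents that add atoms: acetic anhydride, CC(=O)OC(C)=O
Why: DMAP-catalysed acylation caps the C5 allylic hydroxyl, which would otherwise direct the epoxidation of step 15 to C3=C4, as an ester that the hydride of step 16 removes without a separate step.

Step 12
Reactants: 20 C5 acetate
Product: 21 C13 ketone (ketal removed)
Conditions: 2 M aq. HCl, THF, rt
Reagents that add atoms: water, O
Why: Acid-catalysed ketal hydrolysis frees the C13 ketone, the sulfonamide, allylic acetate and trisubstituted alkene being stable to dilute acid at room temperature.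

Step 13
Reactants: 21 C13 ketone
Product: 23 ring-A enone (C13=O, C14=C15–CH3), via silyl enol ether 22 (not isolated)
Conditions: Me3SiOSO2CF3, Et3N, CH2Cl2, 0 °C; then Pd(OAc)2 (1.2 equiv), MeCN, rt
Reagents that add atoms: none
Why: Saegusa–Ito dehydrogenation, in which soft enolisation can only give the C13–C14 silyl enol ether (C12 is quaternary) and Pd(OAc)2 converts it through a palladium enolate and β-hydride elimination of H-15 into the enone, erasing the temporary C15 centre.

Step 14
Reactants: 23 ring-A enone
Product: 24 13-allylic alcohol (hydroxyl on the upper face, cis to ring B)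
Conditions: NaBH4, CeCl3·7H2O, MeOH, −78 °C
Reagents that add atoms: none
Why: Luche 1,2-reduction, in which the small hydride is expected to attack C13 axially and anti to the pseudo-axial C12–C4 bond (from the side of the C11 methylene), placing the new hydroxyl on the upper face and setting C13.

Step 15
Reactants: 24 13-allylic alcohol
Product: 25 14,15-epoxy-13-ol (epoxide cis to the hydroxyl)
Conditions: VO(acac)2 (5 mol %), t-BuOOH, CH2Cl2, 0 °C → rt
Reagents that add atoms: tert-butyl hydroperoxide, CC(C)(C)OO
Why: Vanadium-catalysed hydroxyl-directed epoxidation delivers oxygen to C14=C15 from the face of the 13-hydroxyl (C15–O up, methyl down) and is far faster for this allylic alkene than for the merely homoallylic C3=C4 bond.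

Step 16
Reactants: 25 epoxy alcohol
Product: 26 N-tosyl 5,13,15-triol (13-OH and 15-OH cis)
Conditions: LiAlH4, THF, 0 °C → rt
Reagents that add atoms: none
Why: Hydride opens the trisubstituted epoxide by SN2 attack at the secondary C14 in the trans-diaxial (Fürst–Plattner) sense, leaving the tertiary 15-alcohol cis to the 13-hydroxyl, and also reduces off the C5 acetate, the sulfonamide being inert at this temperature.

Step 17
Reactants: 26 N-tosyl triol
Product: 27 amino triol (free azonane N–H)
Conditions: NaC10H8 (sodium naphthalenide), DME, −78 °C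
Reagents that add atoms: none
Why: Electron transfer from the naphthalene radical anion cleaves the S–N bond (reductive detosylation) at low temperature without touching the alkoxides or the trisubstituted alkene.

Step 18
Reactants: 27 amino triol
Product: 28 N-formyl triol
Conditions: HCO2CH2CF3, THF, 60 °C
Reagents that add atoms: 2,2,2-trifluoroethyl formate, O=COCC(F)(F)F
Why: Aminolysis of the activated formate (N-formylation) is chemoselective for the secondary amine over the three hydroxyls.

Step 19
Reactants: 28 N-formyl triol
Product: 29 N-formyl 13,15-diol with C5 enone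
Conditions: MnO2 (activated, excess), CH2Cl2, rt
Reagents that add atoms: none
Why: Allylic oxidation with MnO2 converts only the C5 allylic alcohol into the enone, whose (E) geometry is held by ring C, and leaves the saturated secondary 13-alcohol and the tertiary 15-alcohol untouched.

Step 20
Reactants: 29 N-formyl diol enone
Product: 30 target, (3E,7S,12S,13S,15S)-13,15-diacetoxy N-formyl azonane-fused hydrindan-5-one
Conditions: Ac2O, DMAP, Et3N, CH2Cl2, 40 °C
Reagents that add atoms: acetic anhydride, CC(=O)OC(C)=O
Why: DMAP-catalysed acylation with excess anhydride esterifies both the hindered secondary and the tertiary alcohol, the formamide and the enone being inert, to give the target.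

**Compound list**

1 | 5-methylcyclohexane-1,3-dione | CC1CC(=O)CC(=O)C1 | starting material
2 | 3-(benzyloxy)propanal | O=CCCOCc1ccccc1 | starting material
3 | 2-[3-(benzyloxy)propylidene]-5-methylcyclohexane-1,3-dione | CC1CC(=O)C(=CCCOCc2ccccc2)C(=O)C1 | intermediate
4 | 2-[3-(benzyloxy)propyl]-5-methylcyclohexane-1,3-dione (largely enolised) | CC1CC(=O)C(CCCOCc2ccccc2)C(=O)C1 | intermediate
5 | 3-bromoprop-1-yne (propargyl bromide) | C#CCBr | starting material
6 | 2-[3-(benzyloxy)propyl]-5-methyl-2-(prop-2-yn-1-yl)cyclohexane-1,3-dione, propargyl cis to methyl (achiral) | C#CC[C@]1(CCCOCc2ccccc2)C(=O)C[C@H](C)CC1=O | intermediate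
7 | 2-[3-(benzyloxy)propyl]-5-methyl-2-(2-oxopropyl)cyclohexane-1,3-dione, 2-oxopropyl cis to methyl (achiral, prochiral) | CC(=O)C[C@]1(CCCOCc2ccccc2)C(=O)C[C@H](C)CC1=O | intermediate
8 | cis-fused bicyclic ketol: ring B closed, 7-hydroxyl cis to the C11 chain, C5 and C13 ketones, (12R) | O=C1C[C@@H](C)C[C@@]2(O)CC(=O)C[C@]21CCCOCc1ccccc1 | intermediate
9 | (3aR,6S)-3a-[3-(benzyloxy)propyl]-6-methyl-3,3a,6,7-tetrahydro-2H-indene-2,4(5H)-dione (C5 enone, C6=C7; C13 ketone; methyl cis to C4) | O=C1C[C@@H](C)CC2=CC(=O)C[C@]21CCCOCc1ccccc1 | intermediate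
10 | 13-(1,3-dioxolane) ketal of 9 | C12(OCCO1)C[C@@H](C)CC1=CC(=O)C[C@]12CCCOCc1ccccc1 | intermediate
11 | lithium cross-conjugated dienolate of 10 (C5–O–Li, C4=C5, C6=C7) | C12(OCCO1)C[C@@H](C)CC1=CC([O-])=C[C@]12CCCOCc1ccccc1.[Li+] | intermediate
12 | aldol adduct: 10 bearing a 3-(benzyloxy)-1-hydroxypropyl group at C4 (mixture at C3 and C4) | C12(OCCO1)C[C@@H](C)CC1=CC(=O)C(C(O)CCOCc3ccccc3)[C@]12CCCOCc1ccccc1 | intermediate
13 | cis-fused hydrindan-5-one triol (C1-OH, C3-OH, C9-OH; H-7 cis to C11; mixture at C3 and C4; 13-ketal) | C12(OCCO1)C[C@@H](C)C[C@H]1CC(=O)C(C(O)CCO)[C@]12CCCO | intermediate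
14 | 1,3,9-tris(methanesulfonate) of 13 | C12(OCCO1)C[C@@H](C)C[C@H]1CC(=O)C(C(OS(C)(=O)=O)CCOS(C)(=O)=O)[C@]12CCCOS(C)(=O)=O | intermediate
15 | (E)-C3=C4 enone (C5 ketone) 1,9-bis(methanesulfonate), 13-ketal | C12(OCCO1)C[C@@H](C)C[C@H]1CC(=O)/C(=C/CCOS(C)(=O)=O)[C@]12CCCOS(C)(=O)=O | intermediate
16 | (E)-C5 allylic alcohol 1,9-bis(methanesulfonate), 13-ketal (5-OH on the ring-B face toward C13) | C12(OCCO1)C[C@@H](C)C[C@H]1C[C@@H](O)/C(=C/CCOS(C)(=O)=O)[C@]12CCCOS(C)(=O)=O | intermediate
17 | 4-methylbenzenesulfonamide | Cc1ccc(cc1)S(N)(=O)=O | starting material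
18 | mono-N-alkylated sulfonamide (C9–NHTs, C1–OMs; the regioisomer alkylated at C1 closes to the same ring) | C12(OCCO1)C[C@@H](C)C[C@H]1C[C@@H](O)/C(=C/CCOS(C)(=O)=O)[C@]12CCCNS(=O)(=O)c1ccc(C)cc1 | intermediate
19 | N-tosyl azonane tricycle: (E)-C3=C4, 5-hydroxyl, 13-ketal | O1CCOC12C[C@@H](C)C[C@H]3C[C@@H](O)/C4=C/CCN(S(=O)(=O)c5ccc(C)cc5)CCC[C@@]432 | intermediate
20 | 5-acetate of 19 | O1CCOC12C[C@@H](C)C[C@H]3C[C@@H](OC(C)=O)/C4=C/CCN(S(=O)(=O)c5ccc(C)cc5)CCC[C@@]432 | intermediate
21 | N-tosyl tricycle with C13 ketone and 5-acetate | O=C1C[C@@H](C)C[C@H]2C[C@@H](OC(C)=O)/C3=C/CCN(S(=O)(=O)c4ccc(C)cc4)CCC[C@@]321 | intermediate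
22 | C13–C14 trimethylsilyl enol ether of 21 | C[Si](C)(C)OC1=C[C@@H](C)C[C@H]2C[C@@H](OC(C)=O)/C3=C/CCN(S(=O)(=O)c4ccc(C)cc4)CCC[C@@]321 | intermediate
23 | ring-A enone (C13=O, C14=C15–CH3), 5-acetate, N-tosyl | O=C1C=C(C)C[C@H]2C[C@@H](OC(C)=O)/C3=C/CCN(S(=O)(=O)c4ccc(C)cc4)CCC[C@@]321 | intermediate
24 | 13-allylic alcohol (13-OH on the upper face), 5-acetate, N-tosyl | O[C@H]1C=C(C)C[C@H]2C[C@@H](OC(C)=O)/C3=C/CCN(S(=O)(=O)c4ccc(C)cc4)CCC[C@@]321 | intermediate
25 | 14,15-epoxy-13-ol (epoxide and 13-OH both on the upper face, methyl down), 5-acetate, N-tosyl | O[C@H]1[C@H]2O[C@@]2(C)C[C@H]3C[C@@H](OC(C)=O)/C4=C/CCN(S(=O)(=O)c5ccc(C)cc5)CCC[C@@]431 | intermediate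
26 | N-tosyl 5,13,15-triol (13-OH and 15-OH cis, on the upper face) | O[C@H]1C[C@@](C)(O)C[C@H]2C[C@@H](O)/C3=C/CCN(S(=O)(=O)c4ccc(C)cc4)CCC[C@@]321 | intermediate
27 | amino triol (azonane N–H) | O[C@H]1C[C@@](C)(O)C[C@H]2C[C@@H](O)/C3=C/CCNCCC[C@@]321 | intermediate
28 | N-formyl 5,13,15-triol | O[C@H]1C[C@@](C)(O)C[C@H]2C[C@@H](O)/C3=C/CCN(C=O)CCC[C@@]321 | intermediate
29 | N-formyl 13,15-diol with (E)-C3=C4 C5 enone | O[C@H]1C[C@@](C)(O)C[C@H]2CC(=O)/C3=C/CCN(C=O)CCC[C@@]321 | intermediate
30 | target: (3E,7S,12S,13S,15S)-13,15-diacetoxy-N-formyl tricycle (13-OAc and 15-OAc on the upper face, C16 methyl, H-7 and C11 on the lower face) | CC(=O)O[C@H]1C[C@@](C)(OC(C)=O)C[C@H]2CC(=O)/C3=C/CCN(C=O)CCC[C@@]321 | target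

**Step count and risks**

Total step count: 20. Longest linear sequence: 20 steps (1 to 30).

Steps most likely to fail:

Step 8. The elimination may deliver the (Z)-alkylidene ketone or an E/Z mixture, because the alkene forms before any ring constrains it and C2 must sit beside the fully substituted C12. Vinylogous loss of the homoallylic mesylate is a second possible leak. The fallback closes ring C first and eliminates inside the ring, where only the cis-cyclononene (E) geometry is accessible. It sets out from 12. Silylation of the aldol hydroxyl (t-BuMe2SiOSO2CF3, 2,6-lutidine) would give the silyl ether F1. Hydrogenation and hydrogenolysis as in step 7 would give the silyloxy diol F2, and MeSO2Cl/Et3N the bis-mesylate F3. Treatment with 17 and Cs2CO3 at high dilution would pass through the mono-alkylated sulfonamide F4 to the azonane β-silyloxy ketone F5, a β-silyloxy ketone being expected to tolerate carbonate. DBU in toluene at 80 °C would then expel silanolate by E1cB elimination to the in-ring enone F6, and Luche reduction of F6 rejoins the route at 19.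

Step 14. Hydride addition to C13 may show poor or reversed facial selectivity, since the conformational preference of the ring-A enone in the tricycle is not secure, and the wrong carbinol would also misdirect the epoxidation of step 15. The fallback corrects the centre by SN2 inversion instead of relying on the reduction. It sets out from 23: the reduction product, if it is the 13-epimeric alcohol F7, would be submitted to Mitsunobu inversion with chloroacetic acid (PPh3, diisopropyl azodicarboxylate, toluene) to give the inverted chloroacetate F8. Selective methanolysis (K2CO3, MeOH, −10 °C; a chloroacetate is cleaved far faster than the C5 acetate) returns to the route at 24.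

Step 4. Discrimination between the enantiotopic carbonyls may be insufficient, or of the opposite sense, in this five-membered-ring variant. The fallback separates C–C bond formation from stereocontrol while keeping the same aldol disconnection. It sets out from 7: pyrrolidine/AcOH would effect the same aldol condensation without enantiocontrol to give the racemic enedione F9. Ketalisation of its saturated ketone with (2R,3R)-butane-2,3-diol (p-TsOH) would give two diastereomeric ketals, the ketal of the (12R)-enantiomer F10 and the ketal of the (12S)-enantiomer F11, to be separated by chromatography. Hydrolysis of F10 (aq. HCl, THF) returns to the route at 9 as a single enantiomer.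

Further compounds
F1 | step 8 | tert-butyldimethylsilyl ether of aldol adduct 12 (mixture at C3 and C4) | C12(OCCO1)C[C@@H](C)CC1=CC(=O)C(C(O[Si](C)(C)C(C)(C)C)CCOCc3ccccc3)[C@]12CCCOCc1ccccc1
F2 | step 8 | cis-fused hydrindan-5-one 1,9-diol with 3-silyloxy group (mixture at C3 and C4) | C12(OCCO1)C[C@@H](C)C[C@H]1CC(=O)C(C(O[Si](C)(C)C(C)(C)C)CCO)[C@]12CCCO
F3 | step 8 | 1,9-bis(methanesulfonate) of F2 | C12(OCCO1)C[C@@H](C)C[C@H]1CC(=O)C(C(O[Si](C)(C)C(C)(C)C)CCOS(C)(=O)=O)[C@]12CCCOS(C)(=O)=O
F4 | step 8 | mono-N-alkylated sulfonamide from F3 (C9–NHTs, C1–OMs) | C12(OCCO1)C[C@@H](C)C[C@H]1CC(=O)C(C(O[Si](C)(C)C(C)(C)C)CCOS(C)(=O)=O)[C@]12CCCNS(=O)(=O)c1ccc(C)cc1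
F5 | step 8 | N-tosyl azonane β-silyloxy ketone (C5 ketone, 3-silyloxy group, 13-ketal; mixture at C3 and C4) | O1CCOC12C[C@@H](C)C[C@H]3CC(=O)C4C(O[Si](C)(C)C(C)(C)C)CCN(S(=O)(=O)c5ccc(C)cc5)CCC[C@@]432
F6 | step 8 | N-tosyl azonane (E)-C3=C4 C5 enone, 13-ketal | O1CCOC12C[C@@H](C)C[C@H]3CC(=O)/C4=C/CCN(S(=O)(=O)c5ccc(C)cc5)CCC[C@@]432
F7 | step 14 | 13-epimer of allylic alcohol 24 (13-OH on the lower face) | O[C@@H]1C=C(C)C[C@H]2C[C@@H](OC(C)=O)/C3=C/CCN(S(=O)(=O)c4ccc(C)cc4)CCC[C@@]321
F8 | step 14 | 13-chloroacetate of 24 (inverted, ester on the upper face) | ClCC(=O)O[C@H]1C=C(C)C[C@H]2C[C@@H](OC(C)=O)/C3=C/CCN(S(=O)(=O)c4ccc(C)cc4)CCC[C@@]321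
F9 | step 4 | racemic enedione (9 and its enantiomer, 1:1) | O=C1C[C@@H](C)CC2=CC(=O)C[C@]21CCCOCc1ccccc1.O=C1C[C@H](C)CC2=CC(=O)C[C@@]21CCCOCc1ccccc1
F10 | step 4 | (2R,3R)-butane-2,3-diyl ketal at C13 of 9 | C[C@H]1OC2(O[C@@H]1C)C[C@@H](C)CC1=CC(=O)C[C@]12CCCOCc1ccccc1
F11 | step 4 | (2R,3R)-butane-2,3-diyl ketal at C13 of the enantiomer of 9 | C[C@H]1OC2(O[C@@H]1C)C[C@H](C)CC1=CC(=O)C[C@@]12CCCOCc1ccccc1
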